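**Retrosynthetic overview**

- Target 14 comes from flavanone 13 by cleavage of the C5 methyl ether next to the C4 carbonyl. 13 comes from 4-methoxyflavan 12 by oxidation of the C4 methyl ether.
- The strategy rests on ring C: it divides into the four-atom unit O1–C8a–C4a–C4 carried by ring A and the two-carbon unit C2–C3, which is the vinyl group of a styrene bearing ring B.
- An oxa-[4+2] cycloaddition of ortho-quinone methide 11 (from salicylaldehyde dimethyl acetal 10) with styrene 9 forms O1–C2 and C3–C4 and sets C2.
- 10 comes from aldehyde 7 and the symmetric phenol 6, made from 3,5-dimethoxyphenol 1 and prenyl bromide 3. 9 comes from aldehyde 8 by Wittig methylenation.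
- Rings A and B are bought; ring C is the only ring formed (step 7).

Key step: step 7

The enantiomer of the chiral acid that delivers the 2S configuration is chosen by trial. Prenyl stands for 3-methylbut-2-en-1-yl.

**Route**

Step 1
Reactants: 1 3,5-dimethoxyphenol
Product: 2 (3,5-dimethoxyphenoxy)triisopropylsilane
Conditions: TIPSCl, imidazole, DMF, rt
Reagents that add atoms: triisopropylsilyl chloride, CC(C)[Si](Cl)(C(C)C)C(C)C
Why: Silyl ether formation masks the acidic OH, and the bulky triisopropylsilyl group shields both positions ortho to it for the metalation that follows.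

Step 2
Reactants: 2 (3,5-dimethoxyphenoxy)triisopropylsilane; 3 prenyl bromide (1-bromo-3-methylbut-2-ene)
Product: 5 [3,5-dimethoxy-4-(3-methylbut-2-en-1-yl)phenoxy]triisopropylsilane, via aryllithium 4 (not isolated)
Conditions: n-BuLi, TMEDA, THF, 0 °C; then CuBr·SMe2 (10 mol %), 3, −78 °C → rt
Reagents that add atoms: none
Why: Directed ortho-metalation should occur at the carbon flanked by both methoxy groups, because the bulky silyl ether is a poor director and blocks its neighbours; copper-catalysed allylic substitution on the primary bromide should then give the linear (SN2) prenyl arene.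

Step 3
Reactants: 5 [3,5-dimethoxy-4-(3-methylbut-2-en-1-yl)phenoxy]triisopropylsilane
Product: 6 3,5-dimethoxy-4-(3-methylbut-2-en-1-yl)phenol
Conditions: TBAF, THF, 0 °C; AcOH quench
Reagents that add atoms: none
Why: Fluoride-induced cleavage of the aryl silyl ether, driven by the Si–F bond, leaves the methyl ethers and the alkene untouched.

Step 4
Reactants: 6 3,5-dimethoxy-4-(3-methylbut-2-en-1-yl)phenol
Product: 7 6-hydroxy-2,4-dimethoxy-3-(3-methylbut-2-en-1-yl)benzaldehyde
Conditions: MgCl2, Et3N, (CH2O)n, THF, reflux; dilute HCl work-up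
Reagents that add atoms: paraformaldehyde (as formaldehyde), C=O
Why: Casnati–Skattebøl ortho-formylation, in which the magnesium phenoxide directs formaldehyde to the ortho carbon and a second formaldehyde accepts hydride; the two ortho positions are equivalent by symmetry and the para position is blocked, so one aldehyde should form under conditions that spare the prenyl alkene.

Step 5
Reactants: 8 3,4,5-trimethoxybenzaldehyde
Product: 9 3,4,5-trimethoxystyrene
Conditions: Ph3PCH3Br, KOtBu, THF, 0 °C → rt
Reagents that add atoms: methyltriphenylphosphonium bromide, C[P+](c1ccccc1)(c1ccccc1)c1ccccc1.[Br-]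
Why: Wittig methylenation of a non-enolisable aromatic aldehyde with the unstabilised ylide is a dependable way to the styrene.

Step 6
Reactants: 7 6-hydroxy-2,4-dimethoxy-3-(3-methylbut-2-en-1-yl)benzaldehyde
Product: 10 2-(dimethoxymethyl)-3,5-dimethoxy-4-(3-methylbut-2-en-1-yl)phenol
Conditions: HC(OMe)3, MeOH, TsOH·H2O (2 mol %), rt; then solid K2CO3, filter, evaporate; crude 10 used at once
Reagents that add atoms: trimethyl orthoformate, COC(OC)OC; methanol, CO
Why: Acid-catalysed acetalisation, with the orthoformate taking up the water, should convert the aldehyde fully; neutralisation before concentration keeps the electron-rich acetal from ionising.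

Step 7
Reactants: 10 2-(dimethoxymethyl)-3,5-dimethoxy-4-(3-methylbut-2-en-1-yl)phenol; 9 3,4,5-trimethoxystyrene (3 equiv)
Product: 12 (2S,4S)-4,5,7-trimethoxy-6-(3-methylbut-2-en-1-yl)-2-(3,4,5-trimethoxyphenyl)chromane (2,4-cis), via ortho-quinone methide 11 (not isolated)
Conditions: imidodiphosphorimidate HN[P(=NSO2CF3)(OR*O)]2 with R*(O)2 = 3,3′-diphenyl-1,1′-binaphthalene-2,2′-diolate (5 mol %, the enantiomer that furnishes the 2S chromane), 5 Å MS, CH2Cl2/cyclohexane, −40 °C; Et3N quench
Reagents that add atoms: none
Why: Proposed new method: the chiral acid protonates one acetal oxygen of 10 and expels methanol, giving the O-protonated form of ortho-quinone methide 11 (a 2-hydroxyaryl oxocarbenium ion) as a contact ion pair inside the chiral anion pocket; the terminal carbon of 9 attacks C4 and the ring A oxygen captures the developing benzylic cation at C2 in a concerted but asynchronous inverse-electron-demand oxa-[4+2] step that returns the proton to the catalyst. The closest known reaction type is the achiral Brønsted or Lewis acid-promoted hetero-Diels–Alder reaction of ortho-quinone methides from salicylaldehyde acetals with styrenes, which gives racemic 2,4-cis-4-alkoxyflavans. Ring C closes as a six-membered ring by cycloaddition, the C3–C4 bond leading and the O1–C2 bond following, and the aryl group of 9 fixes the regiochemistry by stabilising positive charge at C2. C2 is set by the enantiofacial approach of the styrene to the ion-paired heterodiene under control of the chiral counter-anion; C4 follows from the endo transition state (2,4-cis) and is erased in step 8. The step needs chemoselectivity for the styrene over the prenyl alkene, which the excess of 9 should secure, since the prenyl group sits meta to the cationic carbon and cannot reach it within its own molecule; it also needs a free ortho hydroxyl, which the phenol of 10 supplies.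

Step 8
Reactants: 12 (2S,4S)-4,5,7-trimethoxy-6-(3-methylbut-2-en-1-yl)-2-(3,4,5-trimethoxyphenyl)chromane
Product: 13 (2S)-5,7-dimethoxy-6-(3-methylbut-2-en-1-yl)-2-(3,4,5-trimethoxyphenyl)chroman-4-one
Conditions: DDQ (1.2 equiv), CH2Cl2/pH 7 phosphate buffer (10:1), 0 °C
Reagents that add atoms: water, O
Why: DDQ oxidation of a benzylic methyl ether: hydride abstraction from the pseudo-axial C4–H (activated by the α-methoxy group and the three oxygen donors of ring A), capture of the cation by water and loss of methanol should give the ketone, which deactivates ring A towards further oxidation and leaves C2 untouched.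

Step 9
Reactants: 13 (2S)-5,7-dimethoxy-6-(3-methylbut-2-en-1-yl)-2-(3,4,5-trimethoxyphenyl)chroman-4-one
Product: 14 (2S)-5-hydroxy-7-methoxy-6-(3-methylbut-2-en-1-yl)-2-(3,4,5-trimethoxyphenyl)chroman-4-one (artoflavanone)
Conditions: MgI2·OEt2 (3 equiv), THF, 50 °C; aqueous Na2S2O3 work-up
Reagents that add atoms: none
Why: Chelation-controlled ether cleavage: magnesium bridges the C4 carbonyl and the peri C5 methoxy oxygen and iodide removes that methyl group by SN2, so the C7 and ring B methyl ethers, the prenyl alkene and C2 (no base, no protic acid) should be left alone.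

**Compound list**

1 | 3,5-dimethoxyphenol | COc1cc(O)cc(OC)c1 | starting material
2 | (3,5-dimethoxyphenoxy)triisopropylsilane | COc1cc(O[Si](C(C)C)(C(C)C)C(C)C)cc(OC)c1 | intermediate
3 | prenyl bromide (1-bromo-3-methylbut-2-ene) | CC(C)=CCBr | starting material
4 | [2,6-dimethoxy-4-(triisopropylsilyloxy)phenyl]lithium | [Li]c1c(OC)cc(O[Si](C(C)C)(C(C)C)C(C)C)cc1OC | intermediate
5 | [3,5-dimethoxy-4-(3-methylbut-2-en-1-yl)phenoxy]triisopropylsilane | COc1cc(O[Si](C(C)C)(C(C)C)C(C)C)cc(OC)c1CC=C(C)C | intermediate
6 | 3,5-dimethoxy-4-(3-methylbut-2-en-1-yl)phenol | COc1cc(O)cc(OC)c1CC=C(C)C | intermediate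
7 | 6-hydroxy-2,4-dimethoxy-3-(3-methylbut-2-en-1-yl)benzaldehyde | O=Cc1c(O)cc(OC)c(CC=C(C)C)c1OC | intermediate
8 | 3,4,5-trimethoxybenzaldehyde | COc1cc(C=O)cc(OC)c1OC | starting material
9 | 3,4,5-trimethoxystyrene | C=Cc1cc(OC)c(OC)c(OC)c1 | intermediate
10 | 2-(dimethoxymethyl)-3,5-dimethoxy-4-(3-methylbut-2-en-1-yl)phenol | COC(OC)c1c(O)cc(OC)c(CC=C(C)C)c1OC | intermediate
11 | 3,5-dimethoxy-6-(methoxymethylidene)-4-(3-methylbut-2-en-1-yl)cyclohexa-2,4-dien-1-one (ortho-quinone methide) | COC=C1C(=O)C=C(OC)C(CC=C(C)C)=C1OC | intermediate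
12 | (2S,4S)-4,5,7-trimethoxy-6-(3-methylbut-2-en-1-yl)-2-(3,4,5-trimethoxyphenyl)chromane (2,4-cis) | COc1cc2c(c(OC)c1CC=C(C)C)[C@@H](OC)C[C@@H](c1cc(OC)c(OC)c(OC)c1)O2 | intermediate
13 | (2S)-5,7-dimethoxy-6-(3-methylbut-2-en-1-yl)-2-(3,4,5-trimethoxyphenyl)chroman-4-one | COc1cc2c(c(OC)c1CC=C(C)C)C(=O)C[C@@H](c1cc(OC)c(OC)c(OC)c1)O2 | intermediate
14 | (2S)-5-hydroxy-7-methoxy-6-(3-methylbut-2-en-1-yl)-2-(3,4,5-trimethoxyphenyl)chroman-4-one (artoflavanone) | COc1cc2c(c(O)c1CC=C(C)C)C(=O)C[C@@H](c1cc(OC)c(OC)c(OC)c1)O2 | target

**Step count**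

Total: 9 steps. Longest linear sequence: 8 steps (steps 1, 2, 3, 4, 6, 7, 8, 9); step 5 is a one-step branch.

**Steps most likely to fail**

Step 7. The ion pair may give too little enantiofacial discrimination, or the cation may be consumed by the prenyl alkene of a second molecule and oligomerise. The fallback uses known chemistry, sets out from 10 and 9 and rejoins at 13. The cycloaddition is run with an achiral acid, Sc(OTf)3 (10 mol %) in CH2Cl2 at 0 °C, to give the racemic 2,4-cis-4-methoxyflavan F1. DDQ and water as in step 8 should convert this into the racemic flavanone F2. A kinetic resolution by Noyori–Ikariya asymmetric transfer hydrogenation with RuCl[(R,R)-TsDPEN](p-cymene) and HCO2H/Et3N, stopped near half conversion, should reduce the (2R) enantiomer to the (2R,4R)-cis-flavan-4-ol F3 and leave the (2S)-flavanone 13. The sense of matching follows the usual model for aryl ketones and would be confirmed on the first run; half of the material is given up.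

Step 8. Hydride abstraction may compete at the benzylic and allylic CH2 of the prenyl group, or the cation may lose a C3 proton and be dehydrogenated further, which would erase C2. The fallback sets out from 12 and rejoins at 13 without a hydride-abstracting oxidant. Solvolysis of the ionisable C4 methyl ether in dilute aqueous acid (PPTS, acetone/water, 0 °C → rt) should give the (2S)-flavan-4-ol F4 as a mixture of C4 epimers. Oxidation of this benzylic alcohol with Dess–Martin periodinane (NaHCO3, CH2Cl2) should then give 13.

Step 6. The electron-rich free-phenol acetal may ionise during concentration, lose methanol and self-condense, or revert to the aldehyde with adventitious water. The fallback sets out from 7 and rejoins at 10, and releases the phenol only under basic conditions. Acetylation (Ac2O, pyridine, DMAP) should give 2-formyl-3,5-dimethoxy-4-prenylphenyl acetate F5. Acetalisation as in step 6 should give 2-(dimethoxymethyl)-3,5-dimethoxy-4-prenylphenyl acetate F6, which has no free phenol and can be purified on Et3N-deactivated silica. Methanolysis of the acetate (K2CO3, MeOH, 0 °C; pH 7 buffer) should then deliver 10 directly before the key step.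

**Further compounds**

F1 | step 7 | racemic 2,4-cis-4,5,7-trimethoxy-6-prenyl-2-(3,4,5-trimethoxyphenyl)chromane (both enantiomers) | COc1cc2c(c(OC)c1CC=C(C)C)[C@@H](OC)C[C@@H](c1cc(OC)c(OC)c(OC)c1)O2.COc1cc2c(c(OC)c1CC=C(C)C)[C@H](OC)C[C@H](c1cc(OC)c(OC)c(OC)c1)O2
F2 | step 7 | racemic 5,7-dimethoxy-6-prenyl-2-(3,4,5-trimethoxyphenyl)chroman-4-one (both enantiomers) | COc1cc2c(c(OC)c1CC=C(C)C)C(=O)C[C@@H](c1cc(OC)c(OC)c(OC)c1)O2.COc1cc2c(c(OC)c1CC=C(C)C)C(=O)C[C@H](c1cc(OC)c(OC)c(OC)c1)O2
F3 | step 7 | (2R,4R)-5,7-dimethoxy-6-prenyl-2-(3,4,5-trimethoxyphenyl)chroman-4-ol (2,4-cis) | COc1cc2c(c(OC)c1CC=C(C)C)[C@H](O)C[C@H](c1cc(OC)c(OC)c(OC)c1)O2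
F4 | step 8 | (2S)-5,7-dimethoxy-6-prenyl-2-(3,4,5-trimethoxyphenyl)chroman-4-ol, mixture of C4 epimers | COc1cc2c(c(OC)c1CC=C(C)C)C(O)C[C@@H](c1cc(OC)c(OC)c(OC)c1)O2
F5 | step 6 | 2-formyl-3,5-dimethoxy-4-prenylphenyl acetate | CC(=O)Oc1cc(OC)c(CC=C(C)C)c(OC)c1C=O
F6 | step 6 | 2-(dimethoxymethyl)-3,5-dimethoxy-4-prenylphenyl acetate | CC(=O)Oc1cc(OC)c(CC=C(C)C)c(OC)c1C(OC)OC
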